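**Retrosynthetic overview**
1. The hydroxyquinone is unveiled last by oxidation of the 2',4'-dihydroxy-3'-prenyl isoflavan 17; both prenyl groups come from aryl bromides in 14, so that no prenyl alkene is present during the earlier ozonolysis.
2. The pyran ring is closed by Mitsunobu O-alkylation of the ring A phenol with the primary alcohol of 13; that CH2OH comes from ozonolysis/reduction of a propenyl group.
3. The C3 stereocentre and the C3–C1' bond come from an aromatic Claisen rearrangement of the (R,E)-aryl allyl ether 8, with 1,3-chirality transfer through a chair transition state.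
4. Ether 8 comes from Mitsunobu inversion of the (S,E)-allylic alcohol 6 with 2-bromoresorcinol; 6 comes from cross-metathesis of the C-allyl arene 4 with (S)-but-3-en-2-ol; 4 comes from an allyl ether Claisen rearrangement on ring A.
5. Ring order: rings A and B are bought as benzenes, the pyran ring is the only ring formed (step 7), and ring B becomes the quinone in step 10.

Assumption: 4-bromo-3,5-dimethoxyphenol (1), (S)-but-3-en-2-ol (5, L-lactate series) and 2-bromoresorcinol (7) are catalogue compounds; simple reagents (allyl bromide, TBSCl, MOMCl, prenyl bromide) are not numbered.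

**Step 1**
Reactants: 1 4-bromo-3,5-dimethoxyphenol
Product: 2 5-(allyloxy)-2-bromo-1,3-dimethoxybenzene
Conditions: allyl bromide, K2CO3, acetone, reflux
Reagents that add atoms: allyl bromide, C=CCBr
Why: Williamson ether synthesis, SN2 attack of the phenoxide on allyl bromide; no stereocentre is involved.

**Step 2**
Reactants: 2 5-(allyloxy)-2-bromo-1,3-dimethoxybenzene
Product: 4 (2-allyl-4-bromo-3,5-dimethoxyphenoxy)(tert-butyl)dimethylsilane, via C-allyl phenol 3 (not isolated)
Conditions: NMP, 200 °C (sealed tube); cool to rt, imidazole, TBSCl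
Reagents that add atoms: tert-butyldimethylsilyl chloride, CC(C)(C)[Si](C)(C)Cl
Why: Aromatic Claisen rearrangement ([3,3]-sigmatropic) places the allyl group on one of the two equivalent free ortho carbons, and the phenol is silylated in the same pot so that it stays out of the later Mitsunobu etherification.

**Step 3**
Reactants: 4 (2-allyl-4-bromo-3,5-dimethoxyphenoxy)(tert-butyl)dimethylsilane; 5 (S)-but-3-en-2-ol (3 equiv)
Product: 6 (2S,3E)-5-[3-bromo-6-(tert-butyldimethylsilyloxy)-2,4-dimethoxyphenyl]pent-3-en-2-ol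
Conditions: second-generation Grubbs catalyst (5 mol %), CH2Cl2, 40 °C
Reagents that add atoms: none
Why: Olefin cross-metathesis of the allyl arene with the secondary allylic alcohol is E-selective and does not touch the bought carbinol stereocentre; the minor Z isomer is removed by chromatography because it would lead to the enantiomeric series.

**Step 4**
Reactants: 6 (2S,3E)-allylic alcohol; 7 2-bromobenzene-1,3-diol (3 equiv)
Product: 8 2-bromo-3-{[(2R,3E)-5-[3-bromo-6-(tert-butyldimethylsilyloxy)-2,4-dimethoxyphenyl]pent-3-en-2-yl]oxy}phenol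
Conditions: PPh3, DIAD, THF, 0 °C → rt
Reagents that add atoms: none
Why: Mitsunobu etherification, in which the acidic bromoresorcinol (in excess, to favour the mono-ether) displaces the oxyphosphonium by SN2 with inversion, turning the (S)-carbinol into the (R)-aryl ether.

**Step 5**
Reactants: 8 (R,E)-aryl allyl ether
Product: 10 bis(methoxymethyl) ether of 2-bromo-4-{(2S,3E)-1-[3-bromo-6-(tert-butyldimethylsilyloxy)-2,4-dimethoxyphenyl]pent-3-en-2-yl}benzene-1,3-diol, via resorcinol 9 (not isolated)
Conditions: 1,2-dichlorobenzene, 160 °C; cool to 0 °C, CH2Cl2, i-Pr2NEt, MOMCl, 0 °C → rt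
Reagents that add atoms: chloromethyl methyl ether, COCCl
Why: Aromatic Claisen rearrangement ([3,3]-sigmatropic) to the only free ortho carbon (the other carries Br) through a chair transition state with the methyl group equatorial; the C–C bond forms on the allyl face from which the C–O bond leaves, so the (R)-carbinol centre sets the new benzylic centre (S here, R in later compounds by CIP priority change only) and an E-propenyl group, and both phenols are then capped as MOM ethers.

**Step 6**
Reactants: 10 bis(MOM) ether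
Product: 13 4-bromo-2-{(2R)-2-[3-bromo-2,4-bis(methoxymethoxy)phenyl]-3-hydroxypropyl}-3,5-dimethoxyphenol, via aldehyde 11 (not isolated), via silyl ether alcohol 12 (not isolated)
Conditions: O3, CH2Cl2/MeOH (4:1), −78 °C (Sudan Red 7B end point); NaBH4, −78 → 0 °C; then K2CO3, MeOH, rt
Reagents that add atoms: ozone, [O-][O+]=O
Why: Ozonolysis cleaves the only alkene, immediate NaBH4 reduction gives the primary alcohol before the α-aryl aldehyde can epimerise, and K2CO3/MeOH selectively methanolyses the aryl silyl ether while MOM ethers and aryl bromides survive.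

**Step 7**
Reactants: 13 phenol–primary alcohol
Product: 14 (3R)-6-bromo-3-[3-bromo-2,4-bis(methoxymethoxy)phenyl]-5,7-dimethoxychromane
Conditions: PPh3, DIAD, THF (0.02 M), 0 °C → rt
Reagents that add atoms: none
Why: Intramolecular Mitsunobu etherification (6-exo-tet) of the only free phenol onto the activated primary carbon closes the pyran ring; the reaction is not at the stereocentre, so C3 is untouched.

**Step 8**
Reactants: 14 dibromo chromane
Product: 16 (3R)-3-[2,4-bis(methoxymethoxy)-3-(3-methylbut-2-enyl)phenyl]-5,7-dimethoxy-6-(3-methylbut-2-enyl)chromane, via dilithio species 15 (not isolated)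
Conditions: t-BuLi (4.4 equiv), THF, −78 °C; CuBr·SMe2 (0.3 equiv), prenyl bromide (4 equiv), −78 → 0 °C
Reagents that add atoms: 1-bromo-3-methylbut-2-ene, CC(C)=CCBr
Why: Double bromine–lithium exchange gives two aryllithiums, each flanked and stabilised by two ether oxygens, and copper-catalysed allylic substitution at the unhindered CH2 terminus of prenyl bromide installs both linear prenyl groups.

**Step 9**
Reactants: 16 bis(MOM) ether
Product: 17 4-[(3R)-5,7-dimethoxy-6-(3-methylbut-2-enyl)chroman-3-yl]-2-(3-methylbut-2-enyl)benzene-1,3-diol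
Conditions: HCl (2 M aq.), MeOH, rt → 40 °C
Reagents that add atoms: none
Why: Acid-catalysed acetal cleavage of the two MOM ethers under conditions mild enough to avoid cyclisation of the ortho-prenyl phenol to a dimethylchromane.

**Step 10**
Reactants: 17 resorcinol
Product: 18 2-hydroxy-5-[(3R)-5,7-dimethoxy-6-(3-methylbut-2-enyl)chroman-3-yl]-3-(3-methylbut-2-enyl)cyclohexa-2,5-diene-1,4-dione (target)
Conditions: (KSO3)2NO (potassium nitrosodisulfonate, 3 equiv), KH2PO4 buffer (pH 6), acetone/H2O, 0 °C → rt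
Reagents that add atoms: potassium nitrosodisulfonate, [K+].[K+].[O]N(S(=O)(=O)[O-])S(=O)(=O)[O-]
Why: Teuber oxidation introduces oxygen at the only free position para to the 2'-OH (ortho to the 4'-OH), and the product settles as the 2-hydroxy-1,4-benzoquinone tautomer; ring A has no free phenol and the prenyl groups are inert.

**Compound list**
1 | 4-bromo-3,5-dimethoxyphenol | COc1cc(O)cc(OC)c1Br | starting material
2 | 5-(allyloxy)-2-bromo-1,3-dimethoxybenzene | C=CCOc1cc(OC)c(Br)c(OC)c1 | intermediate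
3 | 2-allyl-4-bromo-3,5-dimethoxyphenol | C=CCc1c(O)cc(OC)c(Br)c1OC | intermediate
4 | (2-allyl-4-bromo-3,5-dimethoxyphenoxy)(tert-butyl)dimethylsilane | C=CCc1c(O[Si](C)(C)C(C)(C)C)cc(OC)c(Br)c1OC | intermediate
5 | (S)-but-3-en-2-ol | C[C@H](O)C=C | starting material
6 | (2S,3E)-5-[3-bromo-6-(tert-butyldimethylsilyloxy)-2,4-dimethoxyphenyl]pent-3-en-2-ol | C[C@H](O)/C=C/Cc1c(O[Si](C)(C)C(C)(C)C)cc(OC)c(Br)c1OC | intermediate
7 | 2-bromobenzene-1,3-diol (2-bromoresorcinol) | Oc1cccc(O)c1Br | starting material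
8 | 2-bromo-3-{[(2R,3E)-5-[3-bromo-6-(tert-butyldimethylsilyloxy)-2,4-dimethoxyphenyl]pent-3-en-2-yl]oxy}phenol | C[C@@H](Oc1cccc(O)c1Br)/C=C/Cc1c(O[Si](C)(C)C(C)(C)C)cc(OC)c(Br)c1OC | intermediate
9 | 2-bromo-4-{(2S,3E)-1-[3-bromo-6-(tert-butyldimethylsilyloxy)-2,4-dimethoxyphenyl]pent-3-en-2-yl}benzene-1,3-diol | C/C=C/[C@H](Cc1c(O[Si](C)(C)C(C)(C)C)cc(OC)c(Br)c1OC)c1ccc(O)c(Br)c1O | intermediate
10 | {4-bromo-2-[(2S,3E)-2-[3-bromo-2,4-bis(methoxymethoxy)phenyl]pent-3-en-1-yl]-3,5-dimethoxyphenoxy}(tert-butyl)dimethylsilane | C/C=C/[C@H](Cc1c(O[Si](C)(C)C(C)(C)C)cc(OC)c(Br)c1OC)c1ccc(OCOC)c(Br)c1OCOC | intermediate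
11 | (2R)-2-[3-bromo-2,4-bis(methoxymethoxy)phenyl]-3-[3-bromo-6-(tert-butyldimethylsilyloxy)-2,4-dimethoxyphenyl]propanal | O=C[C@H](Cc1c(O[Si](C)(C)C(C)(C)C)cc(OC)c(Br)c1OC)c1ccc(OCOC)c(Br)c1OCOC | intermediate
12 | (2R)-2-[3-bromo-2,4-bis(methoxymethoxy)phenyl]-3-[3-bromo-6-(tert-butyldimethylsilyloxy)-2,4-dimethoxyphenyl]propan-1-ol | OC[C@H](Cc1c(O[Si](C)(C)C(C)(C)C)cc(OC)c(Br)c1OC)c1ccc(OCOC)c(Br)c1OCOC | intermediate
13 | 4-bromo-2-{(2R)-2-[3-bromo-2,4-bis(methoxymethoxy)phenyl]-3-hydroxypropyl}-3,5-dimethoxyphenol | OC[C@H](Cc1c(O)cc(OC)c(Br)c1OC)c1ccc(OCOC)c(Br)c1OCOC | intermediate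
14 | (3R)-6-bromo-3-[3-bromo-2,4-bis(methoxymethoxy)phenyl]-5,7-dimethoxychromane | COc1cc2c(c(OC)c1Br)C[C@H](c1ccc(OCOC)c(Br)c1OCOC)CO2 | intermediate
15 | (3R)-6-lithio-3-[3-lithio-2,4-bis(methoxymethoxy)phenyl]-5,7-dimethoxychromane | COc1cc2c(c(OC)c1[Li])C[C@H](c1ccc(OCOC)c([Li])c1OCOC)CO2 | intermediate
16 | (3R)-3-[2,4-bis(methoxymethoxy)-3-(3-methylbut-2-enyl)phenyl]-5,7-dimethoxy-6-(3-methylbut-2-enyl)chromane | COc1cc2c(c(OC)c1CC=C(C)C)C[C@H](c1ccc(OCOC)c(CC=C(C)C)c1OCOC)CO2 | intermediate
17 | 4-[(3R)-5,7-dimethoxy-6-(3-methylbut-2-enyl)chroman-3-yl]-2-(3-methylbut-2-enyl)benzene-1,3-diol | COc1cc2c(c(OC)c1CC=C(C)C)C[C@H](c1ccc(O)c(CC=C(C)C)c1O)CO2 | intermediate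
18 | 2-hydroxy-5-[(3R)-5,7-dimethoxy-6-(3-methylbut-2-enyl)chroman-3-yl]-3-(3-methylbut-2-enyl)cyclohexa-2,5-diene-1,4-dione | COc1cc2c(c(OC)c1CC=C(C)C)C[C@H](C1=CC(=O)C(O)=C(CC=C(C)C)C1=O)CO2 | target

**Step count and risks**
Total: 10 steps. Longest linear sequence: 10 steps (1 → 18; 5 and 7 enter as bought compounds).

The three steps most likely to fail:

Step 4 (Mitsunobu on the elaborated secondary allylic alcohol). The risks are SN2′ attack, partial loss of configuration through an allyl cation, and bis-etherification. The fallback forms the aryl–O–C bond on a propargylic alcohol, where Mitsunobu inversion is clean, and joins the fragments afterwards. It sets out from 7 and 4. Compound 7 and (S)-but-3-yn-2-ol (PPh3, DIAD, THF) give (R)-2-bromo-3-(but-3-yn-2-yloxy)phenol F1. Semihydrogenation (H2, Pd/CaCO3 poisoned with Pb(OAc)2, quinoline) gives (R)-2-bromo-3-(but-3-en-2-yloxy)phenol F2. Cross-metathesis of F2 with 4 (second-generation Grubbs catalyst, CH2Cl2, 40 °C) returns to the route at 8.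

Step 5 (chirality-transferring Claisen with in situ capping). The risks are para migration past the brominated ortho carbon, reaction of the freshly liberated phenol with the neighbouring alkene at high temperature, and erosion of chirality transfer through the axial-methyl pathway. The fallback stages the protection and runs the rearrangement on a fully capped substrate under Lewis-acid catalysis at low temperature. It sets out from 8. MOMCl (1.1 equiv) and i-Pr2NEt give 2-bromo-1-(methoxymethoxy)-3-{[(2R,3E)-5-[3-bromo-6-(tert-butyldimethylsilyloxy)-2,4-dimethoxyphenyl]pent-3-en-2-yl]oxy}benzene F3. Rearrangement with Eu(fod)3 [tris(6,6,7,7,8,8,8-heptafluoro-2,2-dimethyloctane-3,5-dionato)europium, 10 mol %] in CHCl3 at 50–60 °C gives 2-bromo-6-{(2S,3E)-1-[3-bromo-6-(tert-butyldimethylsilyloxy)-2,4-dimethoxyphenyl]pent-3-en-2-yl}-3-(methoxymethoxy)phenol F4. MOMCl and i-Pr2NEt then return to the route at 10.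

Step 8 (double bromine–lithium exchange and prenylation). The risks are incomplete double exchange, protonation, and SN2′ attack giving reverse-prenyl isomers at the two hindered positions. The fallback replaces the organolithium chemistry with cross-coupling followed by metathesis. It sets out from 14. Stille coupling with allyltributylstannane (Pd(PPh3)4, DMF, 100 °C) gives (3R)-6-allyl-3-[3-allyl-2,4-bis(methoxymethoxy)phenyl]-5,7-dimethoxychromane F5. Cross-metathesis of F5 with 2-methylbut-2-ene (second-generation Grubbs catalyst, CH2Cl2/2-methylbut-2-ene, 40 °C) returns to the route at 16.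

**Further compounds**
F1 | step 4 | (R)-2-bromo-3-(but-3-yn-2-yloxy)phenol | C[C@@H](Oc1cccc(O)c1Br)C#C
F2 | step 4 | (R)-2-bromo-3-(but-3-en-2-yloxy)phenol | C[C@@H](Oc1cccc(O)c1Br)C=C
F3 | step 5 | 2-bromo-1-(methoxymethoxy)-3-{[(2R,3E)-5-[3-bromo-6-(tert-butyldimethylsilyloxy)-2,4-dimethoxyphenyl]pent-3-en-2-yl]oxy}benzene | C[C@@H](Oc1cccc(OCOC)c1Br)/C=C/Cc1c(O[Si](C)(C)C(C)(C)C)cc(OC)c(Br)c1OC
F4 | step 5 | 2-bromo-6-{(2S,3E)-1-[3-bromo-6-(tert-butyldimethylsilyloxy)-2,4-dimethoxyphenyl]pent-3-en-2-yl}-3-(methoxymethoxy)phenol | C/C=C/[C@H](Cc1c(O[Si](C)(C)C(C)(C)C)cc(OC)c(Br)c1OC)c1ccc(OCOC)c(Br)c1O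
F5 | step 8 | (3R)-6-allyl-3-[3-allyl-2,4-bis(methoxymethoxy)phenyl]-5,7-dimethoxychromane | COc1cc2c(c(OC)c1CC=C)C[C@H](c1ccc(OCOC)c(CC=C)c1OCOC)CO2
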